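The constants used here were chosen freely; the flask was simulated.

In this flask the binding step takes from second catalyst what the coupling step gives back, so c(second catalyst) + c(catalyst intermediate) stays at the 2.8 mM charged.

    substrate + free catalyst → free catalyst + open intermediate (k1 = 0.35 M⁻¹ min⁻¹)
    second catalyst + open intermediate ⇌ catalyst intermediate (K2 = 24 M⁻¹, k2 = 11 M⁻¹ min⁻¹)
    solid reagent ⇌ coupling partner, rate k3*(cs3 - [coupling partner]) while solid is left; crystals form when [coupling partner] > cs3 (cs3 = 0.32 M, k3 = 0.61 min⁻¹)
    coupling partner + catalyst intermediate → second catalyst + product (k4 = 0.48 M⁻¹ min⁻¹)

substrate 0.40 M; solid reagent 1.00 M; free catalyst 60 mM; second catalyst 2.8 mM; time 1.0 h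

- as a solid, counted per litre of solution: solid reagent
- at the start none of the solid reagent is in solution
- run time (flask): 1.0 h

- Thursday's: doubling the dissolution coefficient of step 3, all else as stated
- Saturday's: doubling the solubility in step 3, all else as stated
- Tuesday's: doubling the amount of free catalyst, all else as stated

* product at 1.0 h, in percent of the substrate charged
* the change that raises the amount of product at 1.0 h, in percent of the substrate charged most ("none" if none brings more than 2 percentage points) (Thursday's / Saturday's / Tuesday's / none)
* amount of product at 1.0 h, in percent of the substrate charged, after Tuesday's

A second bound stands beside that balance: dissolving from an empty solution, c(coupling partner) climbs towards the solubility, 0.32 M, and stops there while solid is left. You can therefore hold product formation against 4.30 × 10⁻⁴ M min⁻¹, the ceiling rate: the rate of the coupling step with c(coupling partner) at the solubility and the whole charge of second catalyst bound as catalyst intermediate. Set the opening rates of the flask against it, in powers of ten.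

| Rate in the flask | Value | Powers of ten above the ceiling rate |
|---|---|---|
| Dissolution into an empty solution | 0.195 M min⁻¹ | 2.66 |
| Opening of substrate at the start | 0.00840 M min⁻¹ | 1.29 |
| Ceiling rate | 4.30 × 10⁻⁴ M min⁻¹ | 0 |

The top row stands above the second, and its time scale of 1.64 min is short against the hour, so c(coupling partner) comes near the solubility early. The second row says that at the start open intermediate is supplied at more than the ceiling rate, and that supply falls as substrate goes, with a half-life of 0.55 h by the opening step alone. The bottom row, carried through 1.0 h, gives 6.45% of the substrate charged, and this flask starts with second catalyst unbound and no coupling partner in solution, so you must land below that figure.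

Tuesday's moves the second row and Thursday's the first, while the ceiling rate contains neither setting. Saturday's doubles the ceiling to 12.9%. So my reckoning commits to Saturday's and to both yields under 6.45%, and it stops there, without a mean bound share.

The forecast goes further, with 4.4%, 4.9% after Tuesday's and Saturday's as best, since “Doubling the solubility nearly doubles Vmax”.

The flask gives 4.37%, 4.88% after Tuesday's, and Saturday's as best, with a gain of 3.8 percentage points. At 1.00 h in this flask, catalyst intermediate, the resting state of the second catalyst, holds 82.7% of the second catalyst charged, and the hour's mean rate of product formation is 67.8% of the ceiling rate. In the neighbour flask with 0.10 M of substrate, the same ceiling is 25.8% of its own charge. That flask gives 9.62%, which is 37.3% of its ceiling, with catalyst intermediate at 52.0% of the second catalyst at 1.00 h.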